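The pitfall here was to read the asked share as a percentage of the charge, when its denominator holds single ring and the oligomers (open dimer, open trimer, ring dimer). I therefore worked with ρ, single ring over oligomer, both counted by starting material. This is a selectivity factor, the ratio of two amounts made, and the share is ρ/(1+ρ); I followed ρ in temperature and in time.

all flasks: starting material 0.20 M
- alder: protic impurity 0.050 M; temperature −25 °C; run made earlier
- larch: protic impurity 0.075 M; temperature −10 °C; run made earlier
- Wednesday's: protic impurity 0.100 M; temperature 0 °C; time 12 h
- Thursday's: protic impurity 0.100 M; at −20 °C until 6.0 h, from then on at 0 °C; time 12 h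
- Sunday's: protic impurity 0.100 M; temperature −20 °C; time 12 h

- alder (time / h: single ring / %, open dimer / %): 6.00: 28.2, 24.5; 15.0: 33.5, 24.7; 20.0: 33.7, 23.5; 30.0: 29.6, 22.0; 40.0: 26.9, 19.5
- larch (time / h: single ring / %, open dimer / %): 3.00: 47.6, 16.6; 6.00: 44.6, 13.6; 10.0: 40.7, 7.6; 12.0: 39.8, 6.4; 15.0: 36.4, 5.7; 20.0: 35.0, 4.4

(scatter of a reading: 1 percentage point)

- which flask leads in share of single ring in all that became single ring or open dimer or open trimer or ring dimer ("all alike" within 1.5 percentage points) (Wednesday's / Thursday's / Sunday's / all alike)
- share of single ring in all that became single ring or open dimer or open trimer or ring dimer, Wednesday's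
- share of single ring in all that became single ring or open dimer or open trimer or ring dimer, Thursday's
- share of single ring in all that became single ring or open dimer or open trimer or ring dimer, Sunday's

- a species is counted by the starting material in it: one open dimer or ring dimer counts as two
- a species is counted by the starting material in it: one open trimer counts as three

Taking open dimer for the whole oligomer at the first readings, I read ρ as 1.15 in the alder run and 2.87 in the larch run. Carrying that growth geometrically in temperature gave 5.27 at 0 °C. From the first to the last reading, single ring fell in the larch run at a rate which, scaled in proportion to c(protic impurity) up to 0.100 M, came to 0.0241 h⁻¹. The alder run, at −25 °C, gave 0.0225 h⁻¹ on the same scaling, so I held it independent of temperature. This fade rate, the pseudo-first-order loss of single ring per hour at the impurity charged here, acts on the numerator while I kept the oligomer standing. Over 12 h it brought Wednesday's ρ to 3.95, a share of 79.8%.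

The weak link was the larch ratio, since open dimer there was already draining at 0.0781 h⁻¹. Restoring that drain over the first 3.00 h lowered the larch ρ to 2.27. I then committed to a share of 72.8% for Wednesday's and 51.9% for Sunday's, with Thursday's at Sunday's figure or slightly above, and Wednesday's leading.

The forecast, which saw “a ring/oligomer split set early, followed by slow loss of ring”, named Wednesday's as the leader, with 41%, 31% and 33% for Wednesday's, Thursday's and Sunday's.

The flasks gave 59.7%, 52.7% and 51.8% in that order, with Wednesday's leading, so my Wednesday's figure stood 13 percentage points too high.

    starting material ⇌ single ring (K = 2.70, k = 0.00311 min⁻¹, Ea = 72.0 kJ mol⁻¹, ΔH = 36.0 kJ mol⁻¹)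
    2 starting material → open dimer (k = 0.00922 M⁻¹ min⁻¹, Ea = 57.0 kJ mol⁻¹)
    starting material + open dimer → open trimer (k = 0.00739 M⁻¹ min⁻¹, Ea = 54.0 kJ mol⁻¹)
    open dimer → ring dimer (k = 4.73 × 10⁻⁴ min⁻¹, Ea = 81.0 kJ mol⁻¹)
    starting material + protic impurity → quenched substrate (k = 0.0189 M⁻¹ min⁻¹, Ea = 58.0 kJ mol⁻¹)
    (constants at −20 °C)

Thursday's flask at 12.0 h held 34.8% single ring against 31.2% oligomer. Read later, at 20 h, with the oligomer held, the fade rate 0.0241 h⁻¹ acting for 8.00 h leaves 28.7% single ring, a share of 47.9%. That same flask at 20 h held 27.9% single ring, and its share stood at 46.3%.

The data are simulated with made-up constants, noise included.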